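The constants show where the acid set free sits: the equilibrium constant of step 2 times the charged nucleophile is 1400, against 8.9 for the free base, so at the start the nucleophile takes up acid far more strongly than the free base does, and protonated nucleophile comes free as free acid is drained away.

    electrophile + nucleophile → acid set free + product (k1 = 0.58 M⁻¹ s⁻¹)
    nucleophile + acid set free ⇌ protonated nucleophile, settled at all times (K2 = 720 M⁻¹)
    acid set free + free base ⇌ salt of the base (K3 = 37 M⁻¹, k3 = 5.8 M⁻¹ s⁻¹)
    2 nucleophile → homo dimer (k4 = 0.14 M⁻¹ s⁻¹)
    acid set free → by-product carried off (k5 = 0.25 s⁻¹)
    electrophile + acid set free ⇌ idle adduct, settled at all times (K6 = 22 M⁻¹)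
    acid set free + scavenger → scavenged by-product (k7 = 8.8 M⁻¹ s⁻¹)

| setting | grey | red | amber |
|---|---|---|---|
| electrophile | 0.80 M | 0.80 M | 0.80 M |
| nucleophile | 2.00 M | 2.00 M | 2.00 M |
| free base | 0.240 M | 0.310 M | 0.410 M |
| scavenger | 0.640 M | 0.640 M | 0.640 M |
| time | 12 s | 12 s | 12 s |

1. part of the electrophile that has reacted at the end, grey
2. part of the electrophile that has reacted at the end, red
3. part of the electrophile that has reacted at the end, amber
4. what raising the concentration of free base from its lowest to its highest value here does to the part of the electrophile that has reacted (changes below 5 percentage points count as none) (no change / it rises / it falls)

- for acid set free the idle adduct is counted in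
- a doubled species enters its step squared and goes two at a time
- run time (grey): 12 s

I turn the question round. For the part reacted to rise by 5 percentage points from grey to amber, the added free base would have to release enough nucleophile for 0.0400 M of product. To size that, I freeze free base and scavenger at their charges, which makes the loss of free acid pseudo-first-order with a constant of 7.27 s⁻¹ in grey, the way back not counted. I also freeze protonated nucleophile equal to free nucleophile, which puts free acid at 0.001389 M. Over the run this gives what I call the drain, the acid carried out of the flask while those two stay frozen: 0.121 M. This is less than the scavenger charge, so the freezing is fair. Amber's extra free base adds 0.0164 M to the drain, less than the 0.0400 M required, so I commit to no change. The drain also gives a rough estimate of the product. Each turn of step 1 consumes one nucleophile and holds a second as protonated nucleophile until the drain frees it, so, with the homo dimer not counted, I put the product at half the sum of nucleophile charge and drain. In grey that is 1.06 M, above the electrophile charge.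

The forecast gives 89 %, 89.5 % and 90 %, hence no change, and holds that “That drain is dominated by the scavenger, with the free base adding only a small share”.

The simulation gives 89.3 %, 89.4 % and 89.5 %: no change, a change of 0.18 points. In grey, salt of the base, scavenged by-product and by-product carried off together hold 0.222 M at 12.0 s, about twice my drain of 0.121 M, so my frozen ratio ran low. Scaled by that, amber's extra is 0.0301 M, still less than the 0.0400 M required.

The neighbour flask charged with 0.50 M of nucleophile keeps grey's free base and scavenger, hence the same reckoned drain, and my estimate for it, which is no bound, is 0.310 M of product, or 38.8 % of the electrophile charged. That neighbour ends with product at 42.1 % of the electrophile charged, more than the estimate.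

The numbers stand for no real mixture; the flask was simulated.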